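**Retrosynthetic overview**
1. Pyran ring (made last): C–O bond by oxa-6π electrocyclisation of the o-quinone methide tautomer of 2-methoxy-3,6-di(indol-3-yl)-5-prenyl-1,4-benzoquinone.
2. Methoxy group: addition–elimination of methoxide on the corresponding 2-bromoquinone.
3. Key C–C bonds: two intermolecular Michael additions of indole (through C3) to 2-bromo-5-prenyl-1,4-benzoquinone, each followed by re-oxidation of the hydroquinone.
4. Bromo-prenylquinone: from 1,4-dibromo-2,5-dimethoxybenzene by Br/Li exchange and prenylation, then oxidative demethylation.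
5. Ring order: the benzene ring and both indole bicycles are bought intact, the central ring is carried as arene, quinone and arene again, and the pyran ring is the only ring formed.

Assumption: kumbicin C has no stereocentre, and its only non-aromatic C=C lies in the six-membered pyran ring and is necessarily cis, so the target is the single achiral compound drawn.

**Step 1**
Reactants: 1 1,4-dibromo-2,5-dimethoxybenzene; 2 prenyl bromide (1-bromo-3-methylbut-2-ene)
Product: 4 1-bromo-2,5-dimethoxy-4-(3-methylbut-2-en-1-yl)benzene, via aryllithium 3 (not isolated)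
Conditions: n-BuLi (1.0 equiv), THF, −78 °C, 30 min; then CuBr·SMe2 (10 mol%), 2 (1.2 equiv), −78 to 0 °C
Reagents that add atoms: none
Why: Br/Li exchange on the symmetrical dibromide stops cleanly after one bromine at −78 °C, and copper-catalysed allylic substitution of the aryllithium at the primary carbon of 2 gives the linear (SN2) prenyl arene; no stereocentre is formed.

**Step 2**
Reactants: 4 1-bromo-2,5-dimethoxy-4-(3-methylbut-2-en-1-yl)benzene
Product: 5 2-bromo-5-(3-methylbut-2-en-1-yl)-1,4-benzoquinone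
Conditions: (NH4)2Ce(NO3)6 (2.5 equiv), MeCN/H2O (2:1), 0 °C, 20 min
Reagents that add atoms: water, O
Why: Oxidative demethylation of a hydroquinone dimethyl ether by tetravalent cerium is fast at 0 °C, takes both carbonyl oxygens from water and leaves the C–Br bond and the trisubstituted alkene untouched; no stereocentre is formed.

**Step 3**
Reactants: 5 2-bromo-5-(3-methylbut-2-en-1-yl)-1,4-benzoquinone; 6 indole
Product: 8 2-bromo-3-(1H-indol-3-yl)-5-(3-methylbut-2-en-1-yl)-1,4-benzoquinone, via hydroquinone 7 (not isolated)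
Conditions: 6 (1.05 equiv), AcOH, rt, 16 h; concentrate; then DDQ (1.1 equiv), THF, 0 °C
Reagents that add atoms: none
Why: Acid-promoted intermolecular Michael (conjugate) addition of indole C3 to the CH of the more electrophilic, bromine-bearing double bond gives the hydroquinone, which DDQ returns to the quinone; acetic acid is mild enough for the prenyl group, the minor regioisomer would converge in step 4, and no stereocentre is formed.

**Step 4**
Reactants: 8 2-bromo-3-(1H-indol-3-yl)-5-(3-methylbut-2-en-1-yl)-1,4-benzoquinone; 6 indole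
Product: 10 2-bromo-3,6-di(1H-indol-3-yl)-5-(3-methylbut-2-en-1-yl)-1,4-benzoquinone, via hydroquinone 9 (not isolated)
Conditions: 6 (1.5 equiv), AcOH, 40 °C, 24 h; concentrate; then DDQ (1.1 equiv), THF, 0 °C
Reagents that add atoms: none
Why: A second Michael addition of indole C3 takes the only remaining ring CH (beta to the C4 carbonyl, which the first indolyl group does not deactivate by conjugation), and DDQ again oxidises the hydroquinone to the quinone; no stereocentre is formed.

**Step 5**
Reactants: 10 2-bromo-3,6-di(1H-indol-3-yl)-5-(3-methylbut-2-en-1-yl)-1,4-benzoquinone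
Product: 11 2-methoxy-3,6-di(1H-indol-3-yl)-5-(3-methylbut-2-en-1-yl)-1,4-benzoquinone
Conditions: NaOMe (2.0 equiv), MeOH/THF (1:1), −20 to 0 °C, 1 h; AcOH quench
Reagents that add atoms: sodium methoxide, [Na+].[O-]C
Why: Addition–elimination (vinylogous acyl substitution) of methoxide at the single C–Br carbon of the bromoquinone is much faster at or below 0 °C than base-induced isomerisation of the prenyl side chain; no stereocentre is formed.

**Step 6**
Reactants: 11 2-methoxy-3,6-di(1H-indol-3-yl)-5-(3-methylbut-2-en-1-yl)-1,4-benzoquinone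
Product: 13 kumbicin C (5,8-di(1H-indol-3-yl)-7-methoxy-2,2-dimethyl-2H-chromen-6-ol), via o-quinone methide 12 (not isolated)
Conditions: pyridine, 115 °C, Ar, 4 h
Reagents that add atoms: none
Why: Pyridine-mediated tautomerisation of the prenylquinone to the (Z)-o-quinone methide and thermal oxa-6π electrocyclisation onto the C4 oxygen close the 2,2-dimethyl-2H-pyran ring and leave the former C1 oxygen as the free phenol next to the methoxy group; the ring alkene is necessarily cis and no stereocentre is formed.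

**Compound list**
1 | 1,4-dibromo-2,5-dimethoxybenzene | COc1cc(Br)c(OC)cc1Br | starting material
2 | prenyl bromide (1-bromo-3-methylbut-2-ene) | CC(C)=CCBr | starting material
3 | (4-bromo-2,5-dimethoxyphenyl)lithium | [Li]c1cc(OC)c(Br)cc1OC | intermediate
4 | 1-bromo-2,5-dimethoxy-4-(3-methylbut-2-en-1-yl)benzene | COc1cc(CC=C(C)C)c(OC)cc1Br | intermediate
5 | 2-bromo-5-(3-methylbut-2-en-1-yl)-1,4-benzoquinone | O=C1C=C(CC=C(C)C)C(=O)C=C1Br | intermediate
6 | indole | c1ccc2[nH]ccc2c1 | starting material
7 | 2-bromo-3-(1H-indol-3-yl)-5-(3-methylbut-2-en-1-yl)benzene-1,4-diol | Oc1cc(CC=C(C)C)c(O)c(-c2c[nH]c3ccccc23)c1Br | intermediate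
8 | 2-bromo-3-(1H-indol-3-yl)-5-(3-methylbut-2-en-1-yl)-1,4-benzoquinone | O=C1C=C(CC=C(C)C)C(=O)C(-c2c[nH]c3ccccc23)=C1Br | intermediate
9 | 2-bromo-3,6-di(1H-indol-3-yl)-5-(3-methylbut-2-en-1-yl)benzene-1,4-diol | Oc1c(Br)c(-c2c[nH]c3ccccc23)c(O)c(CC=C(C)C)c1-c1c[nH]c2ccccc12 | intermediate
10 | 2-bromo-3,6-di(1H-indol-3-yl)-5-(3-methylbut-2-en-1-yl)-1,4-benzoquinone | O=C1C(-c2c[nH]c3ccccc23)=C(CC=C(C)C)C(=O)C(-c2c[nH]c3ccccc23)=C1Br | intermediate
11 | 2-methoxy-3,6-di(1H-indol-3-yl)-5-(3-methylbut-2-en-1-yl)-1,4-benzoquinone | COC1=C(-c2c[nH]c3ccccc23)C(=O)C(CC=C(C)C)=C(-c2c[nH]c3ccccc23)C1=O | intermediate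
12 | (Z)-4-hydroxy-2,5-di(1H-indol-3-yl)-3-methoxy-6-(3-methylbut-2-en-1-ylidene)cyclohexa-2,4-dien-1-one | COC1=C(-c2c[nH]c3ccccc23)C(=O)/C(=C\C=C(C)C)C(-c2c[nH]c3ccccc23)=C1O | intermediate
13 | kumbicin C (5,8-di(1H-indol-3-yl)-7-methoxy-2,2-dimethyl-2H-chromen-6-ol) | COc1c(O)c(-c2c[nH]c3ccccc23)c2c(c1-c1c[nH]c3ccccc13)OC(C)(C)C=C2 | target

**Totals**
Total step count: 6. Longest linear sequence: 6 steps (1 to 13).

**Three steps most likely to fail**

Step 4 is the weakest step. The second Michael addition must take place next to the prenyl group on a quinone already carrying one donor indolyl group, and the prenyl alkene limits how strong the acid may be. The fallback sets out from indole 6 and forms both indolyl–ring bonds before any prenyl group is present. Indole 6 is added (HCl, THF, rt) to purchased 2,5-dibromo-1,4-benzoquinone F1 to give 2,5-dibromo-3-(1H-indol-3-yl)benzene-1,4-diol F2, which DDQ oxidises in the same flask to 2,5-dibromo-3-(1H-indol-3-yl)-1,4-benzoquinone F3. A second equivalent of 6 (catalytic H2SO4 in AcOH) gives 2,5-dibromo-3,6-di(1H-indol-3-yl)benzene-1,4-diol F4, and DDQ gives 2,5-dibromo-3,6-di(1H-indol-3-yl)-1,4-benzoquinone F5. Both additions here occur next to a halogen, the favourable situation. One of the two equivalent C–Br bonds of F5 is then coupled with purchased tributyl(3-methylbut-2-en-1-yl)stannane F6 (1.0 equiv, Pd(PPh3)4, dioxane, 80 °C, Stille coupling; unreacted F5 is recycled). This comes back to the route at compound 10.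

Step 5 can fail if methoxide deprotonates the prenyl CH2 and the bromoquinone isomerises to a chromenol before the bromide is displaced. The fallback sets out from compound 10 and reverses the order of the last two events. Compound 10 is heated in pyridine first, so that it passes through (Z)-3-bromo-4-hydroxy-2,5-di(1H-indol-3-yl)-6-(3-methylbut-2-en-1-ylidene)cyclohexa-2,4-dien-1-one F7 to 7-bromo-5,8-di(1H-indol-3-yl)-2,2-dimethyl-2H-chromen-6-ol F8. The aryl bromide ortho to the free phenol is then exchanged for methoxide by copper-mediated Ullmann-type methoxylation (NaOMe, CuBr, DMF/MeOH, 110 °C). This comes back to the route at compound 13.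

Step 6 can fail if the electron-rich bis-indolyl quinone decomposes in hot pyridine or the tautomerisation is sluggish. The fallback sets out from compound 11 and closes the ring as a chroman before introducing the alkene. Compound 11 is reduced with Na2S2O4 (THF/H2O) to 2-methoxy-3,6-di(1H-indol-3-yl)-5-(3-methylbut-2-en-1-yl)benzene-1,4-diol F9. Acid-catalysed Markovnikov hydroalkoxylation (TsOH 10 mol%, toluene, 60 °C) by the hydroxyl next to the prenyl group gives 5,8-di(1H-indol-3-yl)-7-methoxy-2,2-dimethylchroman-6-ol F10. Benzylic dehydrogenation with DDQ (1.1 equiv, dioxane, 80 °C), assisted by the para methoxy group, introduces the C3=C4 alkene. This comes back to the route at compound 13.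

**Further compounds**
F1 | step 4 | 2,5-dibromo-1,4-benzoquinone | O=C1C=C(Br)C(=O)C=C1Br
F2 | step 4 | 2,5-dibromo-3-(1H-indol-3-yl)benzene-1,4-diol | Oc1cc(Br)c(O)c(-c2c[nH]c3ccccc23)c1Br
F3 | step 4 | 2,5-dibromo-3-(1H-indol-3-yl)-1,4-benzoquinone | O=C1C=C(Br)C(=O)C(-c2c[nH]c3ccccc23)=C1Br
F4 | step 4 | 2,5-dibromo-3,6-di(1H-indol-3-yl)benzene-1,4-diol | Oc1c(Br)c(-c2c[nH]c3ccccc23)c(O)c(Br)c1-c1c[nH]c2ccccc12
F5 | step 4 | 2,5-dibromo-3,6-di(1H-indol-3-yl)-1,4-benzoquinone | O=C1C(-c2c[nH]c3ccccc23)=C(Br)C(=O)C(-c2c[nH]c3ccccc23)=C1Br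
F6 | step 4 | tributyl(3-methylbut-2-en-1-yl)stannane | CCCC[Sn](CCCC)(CCCC)CC=C(C)C
F7 | step 5 | (Z)-3-bromo-4-hydroxy-2,5-di(1H-indol-3-yl)-6-(3-methylbut-2-en-1-ylidene)cyclohexa-2,4-dien-1-one | BrC1=C(-c2c[nH]c3ccccc23)C(=O)/C(=C\C=C(C)C)C(-c2c[nH]c3ccccc23)=C1O
F8 | step 5 | 7-bromo-5,8-di(1H-indol-3-yl)-2,2-dimethyl-2H-chromen-6-ol | Brc1c(O)c(-c2c[nH]c3ccccc23)c2c(c1-c1c[nH]c3ccccc13)OC(C)(C)C=C2
F9 | step 6 | 2-methoxy-3,6-di(1H-indol-3-yl)-5-(3-methylbut-2-en-1-yl)benzene-1,4-diol | COc1c(O)c(-c2c[nH]c3ccccc23)c(CC=C(C)C)c(O)c1-c1c[nH]c2ccccc12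
F10 | step 6 | 5,8-di(1H-indol-3-yl)-7-methoxy-2,2-dimethylchroman-6-ol | COc1c(O)c(-c2c[nH]c3ccccc23)c2c(c1-c1c[nH]c3ccccc13)OC(C)(C)CC2
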